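# Proposed total synthesis of kadsurenin D from (R)-pulegone by Favorskii ring contraction

## Analysis of the target

Kadsurenin D (23) is a bicyclo[3.2.1]oct-3-ene-2,8-dione, numbered here C1 (bridgehead CH), C2 (enone carbonyl), C3 (methoxy-bearing alkene carbon), C4 (alkene CH), C5 (allyl-bearing bridgehead), C6 (methyl carbon), C7 (aryl carbon) and C8 (bridging carbonyl). Ring A (C1 to C5 plus C8) is a six-membered 2-methoxy-enone and ring B (C1, C7, C6, C5, C8) is a cyclopentanone. The four stereocentres are 1S,5S,6R,7R: on ring B the allyl group at C5 and the aryl group at C7 lie on the face turned away from the C2–C4 bridge and the C6 methyl group lies on the bridge side, so the methyl group is trans to both neighbours, while C1 is tied to C5 by the bridge. The sensitive groups are the terminal alkene (which rules out hydrogenation and late ozonolysis and is at risk with electrophilic palladium), the enol ether (hydrolysed by hot aqueous acid), the electron-rich arene, and the C8/C2 1,3-diketone, which cannot enolise through bridgehead C1 and is therefore open to retro-Claisen cleavage by nucleophilic base. The first difficulty is quaternary C5, which sits next to the C6 stereocentre and carries both C4 and C8. The second is the bridged ring closure: C1 must stay tetrahedral, although C1–H becomes the most acidic proton as soon as C2 and C8 are both carbonyls. The strategy rests on ring B: with its C6 methyl stereocentre, the one-carbon branch C4 on C5 and the C8 carbonyl, it has the substitution pattern of methyl pulegenate (4). The C5–C8 bond of 4 forms when the six-membered ring of (R)-pulegone (1) contracts, and the methyl-bearing carbon of 1 already has the R configuration needed at C6.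

## Retrosynthetic reasoning

**C3=C4 (ring A).** The enol ether double bond of 23 is cut by a retro-aldol condensation. This leads to diketone 20, in which C1 carries the methoxyacetyl group (C2, C3) and C5 carries C4 as a masked aldehyde. A Claisen closure onto a C4 ester was considered and set aside for two reasons. It would leave an oxygen at C4 that must later be removed regioselectively next to the C8 ketone. More seriously, once C1 is acylated its proton is the acidic one, and a C1 enolate cannot be part of the bridged ring (bridgehead double bond), so C3 would have to react from a vanishingly small tautomer against a poor electrophile. With C4 at the aldehyde level the closure is an acid-catalysed aldol condensation through the C3 enol. It is made irreversible by dehydration, delivers C4 as CH directly, and fixes C1 because only the epimer with the acyl group cis to C4 can close.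

**C1–C2.** The methoxyacetyl group of 20 is removed to give ketone 18 and acid chloride 19. C1 is the only enolisable position of 18, so the acylation needs no regiocontrol.

**C7–aryl.** The aryl group of 18 is cut back to enone 14 and aryl bromide 15. Conjugate addition to a cyclopentenone with a substituent at the adjacent carbon is reliably anti, so the C6 methyl group sets C7.

**C1=C7.** Enone 14 comes from saturated ketone 11 by dehydrogenation. Since C5 is quaternary, only one enolate can form.

**Oxidation level of C4.** Acetal 11 is traced to keto ester 8 through diol 9 and keto aldehyde 10. No skeletal bond is cut. The adjustment is placed early, on small intermediates, so that no oxidant has to be used once the 1,3-diketone exists.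

**C5–allyl.** Keto ester 8 is cut at the allyl bond to β-keto ester 6 and allyl bromide 7. The stabilised enolate is alkylated anti to the neighbouring methyl group, which places the ester (C4) cis to the methyl group as the target requires.

**C8=CMe2.** The ketone of 6 is the ozonolysis product of the isopropylidene group of methyl pulegenate 4. At this stage there is no other alkene.

**C5–C8 (ring contraction).** Cyclopentane 4 is reconnected to the cyclohexanone of dibromide 2, which comes from pulegone 1 by bromination. The Favorskii rearrangement forms the C5–C8 bond and ring B, and expels the old carbonyl carbon as the ester that becomes C4. The cheap terpene supplies ring B, the C6 configuration and the handle for C5 in two operations.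

## Alternatives that were turned down

**Alternative 1:** Ring A is disconnected at C1–C2 and C4–C5, and the three carbons C2–C3–C4 come from methoxymalonyl dichloride A2.
- Forward key step: silyl enol ether A1, in which ring B already carries the allyl, methyl and aryl groups, is acylated at C1 by A2. The remaining acyl chloride (or the ketene formed from it) then acylates C5, giving the hydroxy-enone-dione A3.
- For it: two C–C bonds and ring A form in one operation. C1 and C5 react as nucleophiles and become tetrahedral in the bond-forming events, so the C1–H problem of the chosen route does not arise. On this point the alternative is stronger.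
- Against it: A3 carries oxygen at both C2 and C4, and the two enol oxygens sit next to similar bridgeheads, so nothing in the structure directs selective removal of the C4 oxygen in the presence of the C8 ketone. The quaternary centre must form next to the C6 methyl group inside a strained transition state, and five-membered ketones are the less favourable case for this annulation. A2, an α-alkoxy acid chloride, readily loses HCl to a ketene before it acylates. A1 still needs its own source of absolute configuration.
- Comparison: the chosen route is longer in ring A, but it sets C5 by a simple alkylation, reaches C4 as CH without deoxygenation, and takes C6 from the chiral pool.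

**Alternative 2:** Ring B is disconnected at C6–C7 and at the C5–allyl bond.
- Forward key step: the Lewis acid A5, Cu(OTf)2, carrying a chiral bis(oxazoline) ligand, binds the β-keto ester of dienone A4 and triggers conrotatory closure. Allyltrimethylsilane A6 then intercepts the oxyallyl cation at C5 to give cyclopentanone A7.
- For it: absolute configuration comes from a catalyst, and C5, C6 and C7 are set in one step. The two ester carbons of A7 (C2 on C1, C3 via C4 on C5) invite an acyloin-type closure at C2–C3. The resulting 2,3-dioxygenated ring can enolise only toward C4, so the enol ether regiochemistry is settled by structure. On that point it is stronger than the chosen route.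
- Against it: intermolecular capture of the cation at a fully substituted carbon must outrun proton loss while the chiral complex of A5 stays bound, a combination without close precedent. The face of capture relative to the C6 methyl group is not secured. Both alkene geometries of A4 must be controlled. Dissolving-metal acyloin conditions are not compatible with the free C8 ketone, so protection steps follow.
- Comparison: the step count is similar, but the alternative puts its risk on an unproven asymmetric step, where the chosen route uses a long-established ring contraction.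

**Alternative 3:** The C1–C2 bond is disconnected in hydroxy-dione A9.
- Forward key step: a chiral secondary amine of the proline type converts one of the two enantiotopic ketones of prochiral diketo aldehyde A8 into its enamine, and C1 adds to the side-chain aldehyde C2.
- For it: A8 is two steps from simple materials. The bicyclic core with quaternary C5 and bridgehead C1 forms in one catalytic step, and C1 reacts as the natural nucleophile. On brevity to the core it is clearly stronger.
- Against it: A9 lacks every substituent that makes the target difficult. The aryl group at C7 must be introduced. The C6 carbonyl must be turned into a methyl stereocentre while the allyl alkene is present, which excludes hydrogenation of a methylene intermediate. C3 must be oxygenated and the C3=C4 unsaturation introduced. Three carbonyls (C2, C6, C8) must be told apart.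
- Comparison: the chosen route sets C6 from pulegone and C7 by conjugate addition anti to it, where the alternative needs a long post-cyclisation sequence with poorly controlled selectivity.

Key step: step 2

Remark on the chemistry: compounds 2, 4, 9, 12 and 22 are epimer mixtures at a centre that is later made planar, oxidised or eliminated, so one epimer or an unspecified centre is drawn. Diketone 20 is drawn in the diketo form with the C1 configuration that cyclises; C1 is configurationally labile in 20.

## Route

Step 1
Reactants: 1 (R)-(+)-pulegone [(5R)-5-methyl-2-(propan-2-ylidene)cyclohexan-1-one]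
Product: 2 pulegone dibromide [(5R)-2-bromo-2-(2-bromopropan-2-yl)-5-methylcyclohexan-1-one; both C2 epimers; the (2R,5R) epimer is drawn]
Conditions: Br2 (1.0 equiv), NaHCO3, Et2O, −10 °C; used crude
Reagents that add atoms: bromine, BrBr
Why: Electrophilic addition of bromine across the electron-rich tetrasubstituted enone alkene gives the α,β-dibromo ketone; low temperature and the NaHCO3 buffer suppress acid-mediated isomerisation. The methyl stereocentre is not involved, and the new brominated ring carbon forms as a mixture that is destroyed in step 2.

Step 2
Reactants: 2 pulegone dibromide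
Product: 4 methyl pulegenate [methyl (1S,2R)-2-methyl-5-(propan-2-ylidene)cyclopentane-1-carboxylate; trans epimer drawn; cis epimer also formed], via cyclopropanone 3 (not isolated)
Conditions: NaOMe (2.5 equiv), MeOH, 0 °C then reflux
Reagents that add atoms: sodium methoxide, [Na+].[O-]C
Why: Favorskii rearrangement of an α-halo ketone. Methoxide removes a proton from the only enolisable position, the α′-CH2 next to the methyl-bearing carbon, and the enolate displaces the ring bromide by intramolecular substitution (3-exo-tet) to give cyclopropanone 3. Methoxide then adds to the strained carbonyl, and the adduct collapses by breaking the bond between the acyl carbon and the carbon bearing the CMe2Br group, because the negative charge developing there is discharged at once by loss of the tertiary bromide, which restores the isopropylidene group. The result is the C5–C8 bond and five-membered ring B, which arises from the transient three-membered ring by cleavage of the old six-ring bond, with the former carbonyl carbon expelled as the ester that becomes C4. The methyl-bearing carbon has no acidic hydrogen and is untouched, so C6 keeps the R configuration. The ester-bearing centre (later C5) is set without control in the cyclopropanone closure and can equilibrate under NaOMe, which does not matter because it is enolised and alkylated in step 4. The one selectivity needed is the direction of cyclopropanone opening, and the β-bromide secures it. The closest known reaction is the contraction of 2-halocyclohexanones to cyclopentanecarboxylates.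

Step 3
Reactants: 4 methyl pulegenate
Product: 6 methyl (1S,2R)-2-methyl-5-oxocyclopentane-1-carboxylate, via primary ozonide 5 (not isolated)
Conditions: O3, CH2Cl2, −78 °C; then Me2S, −78 °C to rt
Reagents that add atoms: ozone, [O-][O+]=O
Why: Ozonolysis: ozone adds to the only alkene to give primary ozonide 5, which fragments, and Me2S reduces the peroxidic fragments to leave the ring ketone C8. Both epimers of 4 converge, because the ester-bearing carbon of β-keto ester 6 is enolisable and settles as the trans isomer and its enol.

Step 4
Reactants: 6 methyl (1S,2R)-2-methyl-5-oxocyclopentane-1-carboxylate; 7 allyl bromide [3-bromoprop-1-ene]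
Product: 8 methyl (1R,2R)-2-methyl-5-oxo-1-(prop-2-en-1-yl)cyclopentane-1-carboxylate
Conditions: K2CO3, acetone, reflux
Reagents that add atoms: none
Why: C-alkylation of the stabilised β-keto ester enolate creates quaternary C5. The planar enolate should be attacked on the face away from the adjacent C6 methyl group, which puts allyl trans to methyl and the ester (C4) cis to it.

Step 5
Reactants: 8 methyl (1R,2R)-2-methyl-5-oxo-1-(prop-2-en-1-yl)cyclopentane-1-carboxylate
Product: 9 (2S,3R)-2-(hydroxymethyl)-3-methyl-2-(prop-2-en-1-yl)cyclopentan-1-ol [both C1 epimers]
Conditions: LiAlH4, THF, 0 °C to rt; then H2O, aq. NaOH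
Reagents that add atoms: none
Why: Hydride reduction of ketone and ester to the 1,3-diol; the isolated alkene is inert to LiAlH4. The new carbinol centre is unselective and is removed again in step 6.

Step 6
Reactants: 9 (2S,3R)-2-(hydroxymethyl)-3-methyl-2-(prop-2-en-1-yl)cyclopentan-1-ol
Product: 10 (1S,2R)-2-methyl-5-oxo-1-(prop-2-en-1-yl)cyclopentane-1-carbaldehyde
Conditions: (COCl)2, DMSO, CH2Cl2, −78 °C; then Et3N, −78 to 0 °C
Reagents that add atoms: none
Why: Swern oxidation of both alcohols gives the β-keto aldehyde under non-nucleophilic conditions, so the formyl group is not lost by retro-Claisen cleavage. Quaternary C5 cannot epimerise.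

Step 7
Reactants: 10 (1S,2R)-2-methyl-5-oxo-1-(prop-2-en-1-yl)cyclopentane-1-carbaldehyde
Product: 11 (2S,3R)-2-(dimethoxymethyl)-3-methyl-2-(prop-2-en-1-yl)cyclopentan-1-one
Conditions: HC(OMe)3, CeCl3·7H2O (cat.), MeOH, rt
Reagents that add atoms: trimethyl orthoformate, COC(OC)OC
Why: Chemoselective acetalisation: the aldehyde reacts much faster than the hindered cyclopentanone with its quaternary α-carbon, and any ketal that did form would be the first to hydrolyse on work-up. C4 is now held at the aldehyde oxidation level in a base-stable form.

Step 8
Reactants: 11 (2S,3R)-2-(dimethoxymethyl)-3-methyl-2-(prop-2-en-1-yl)cyclopentan-1-one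
Product: 14 (4R,5S)-5-(dimethoxymethyl)-4-methyl-5-(prop-2-en-1-yl)cyclopent-2-en-1-one, via selenide 12 (not isolated), via selenoxide 13 (not isolated)
Conditions: LiN(iPr)2, THF, −78 °C; PhSeBr; then H2O2, pyridine, CH2Cl2, 0 °C to rt
Reagents that add atoms: none
Why: Selenoxide elimination: 11 has a single enolisable position (C1), so selenenylation gives 12 only there, and syn-elimination of selenoxide 13 can only run toward C7, giving the C1=C7 enone. A Pd(OAc)2-mediated dehydrogenation of the silyl enol ether is avoided because it could also couple the enol ether with the allyl group.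

Step 9
Reactants: 14 (4R,5S)-5-(dimethoxymethyl)-4-methyl-5-(prop-2-en-1-yl)cyclopent-2-en-1-one; 15 4-bromoveratrole [4-bromo-1,2-dimethoxybenzene]
Product: 18 (2S,3R,4S)-4-(3,4-dimethoxyphenyl)-2-(dimethoxymethyl)-3-methyl-2-(prop-2-en-1-yl)cyclopentan-1-one, via aryl Grignard reagent 16 (not isolated), via magnesium enolate 17 (not isolated)
Conditions: 15, Mg, THF; then CuBr·SMe2 (10 mol %), 14, THF, −40 °C; sat. aq. NH4Cl
Reagents that add atoms: none
Why: Copper-catalysed conjugate addition of aryl Grignard reagent 16 to the cyclopentenone. The aryl group should enter at C7 anti to the methyl group on the adjacent C6, which sets C7, and protonation of enolate 17 gives the ketone.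

Step 10
Reactants: 18 (2S,3R,4S)-4-(3,4-dimethoxyphenyl)-2-(dimethoxymethyl)-3-methyl-2-(prop-2-en-1-yl)cyclopentan-1-one; 19 methoxyacetyl chloride [2-methoxyacetyl chloride]
Product: 20 (2S,3R,4R,5S)-3-(3,4-dimethoxyphenyl)-5-(dimethoxymethyl)-2-(2-methoxyacetyl)-4-methyl-5-(prop-2-en-1-yl)cyclopentan-1-one
Conditions: LiN(SiMe3)2 (2.2 equiv), toluene, −78 to 0 °C; then 19; sat. aq. NH4Cl
Reagents that add atoms: none
Why: C-acylation of a lithium enolate with an acid chloride in a non-polar solvent, where the second equivalent of base takes up the more acidic product. Only C1 can be enolised. C1 of the 1,3-diketone is configurationally labile, and the drawn epimer (acyl trans to aryl, cis to C4) is both the less crowded one and the one that can cyclise.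

Step 11
Reactants: 20 (2S,3R,4R,5S)-3-(3,4-dimethoxyphenyl)-5-(dimethoxymethyl)-2-(2-methoxyacetyl)-4-methyl-5-(prop-2-en-1-yl)cyclopentan-1-one
Product: 23 kadsurenin D [(1S,5S,6R,7R)-7-(3,4-dimethoxyphenyl)-3-methoxy-6-methyl-5-(prop-2-en-1-yl)bicyclo[3.2.1]oct-3-ene-2,8-dione], via keto aldehyde 21 (not isolated), via aldol 22 (not isolated)
Conditions: TsOH·H2O, acetone/H2O, 40 °C; then TsOH (cat.), toluene, 90 °C, 4 Å MS
Reagents that add atoms: none
Why: Acid unmasks aldehyde 21; the C2 ketone then enolises toward C3, this enol adds to the protonated aldehyde (intramolecular aldol, six-membered ring), and dehydration of 22 to the conjugated enol ether makes the aldol condensation irreversible. Enolisation toward C1 is faster but unproductive, because a C1 enol cannot lie in the bridged ring; it only equilibrates C1, and the epimer with the acyl group cis to C4 closes and fixes C1 as S.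

## Compound list

1 | (R)-(+)-pulegone, (5R)-5-methyl-2-(propan-2-ylidene)cyclohexan-1-one | C[C@@H]1CCC(=C(C)C)C(=O)C1 | starting material
2 | pulegone dibromide, (2R,5R)-2-bromo-2-(2-bromopropan-2-yl)-5-methylcyclohexan-1-one (drawn; formed with its 2S epimer) | C[C@@H]1CC[C@](Br)(C(C)(C)Br)C(=O)C1 | intermediate
3 | cyclopropanone, (4R)-1-(2-bromopropan-2-yl)-4-methylbicyclo[3.1.0]hexan-6-one (ring-fusion carbons unspecified) | C[C@@H]1CCC2(C(C)(C)Br)C(=O)C12 | intermediate (not isolated)
4 | methyl pulegenate, methyl (1S,2R)-2-methyl-5-(propan-2-ylidene)cyclopentane-1-carboxylate (trans epimer drawn; cis epimer also formed) | COC(=O)[C@@H]1C(=C(C)C)CC[C@H]1C | intermediate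
5 | primary ozonide, methyl (6S,7R)-4,4,7-trimethyl-1,2,3-trioxaspiro[4.4]nonane-6-carboxylate (spiro centre unspecified) | COC(=O)[C@@H]1C2(OOOC2(C)C)CC[C@H]1C | intermediate (not isolated)
6 | methyl (1S,2R)-2-methyl-5-oxocyclopentane-1-carboxylate (C1 epimerisable) | COC(=O)[C@@H]1C(=O)CC[C@H]1C | intermediate
7 | allyl bromide, 3-bromoprop-1-ene | C=CCBr | starting material
8 | methyl (1R,2R)-2-methyl-5-oxo-1-(prop-2-en-1-yl)cyclopentane-1-carboxylate | C=CC[C@]1(C(=O)OC)C(=O)CC[C@H]1C | intermediate
9 | (2S,3R)-2-(hydroxymethyl)-3-methyl-2-(prop-2-en-1-yl)cyclopentan-1-ol (both C1 epimers) | C=CC[C@]1(CO)C(O)CC[C@H]1C | intermediate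
10 | (1S,2R)-2-methyl-5-oxo-1-(prop-2-en-1-yl)cyclopentane-1-carbaldehyde | C=CC[C@]1(C=O)C(=O)CC[C@H]1C | intermediate
11 | (2S,3R)-2-(dimethoxymethyl)-3-methyl-2-(prop-2-en-1-yl)cyclopentan-1-one | C=CC[C@]1(C(OC)OC)C(=O)CC[C@H]1C | intermediate
12 | selenide, (2S,3R)-2-(dimethoxymethyl)-3-methyl-5-(phenylselanyl)-2-(prop-2-en-1-yl)cyclopentan-1-one (C5 epimers) | C=CC[C@]1(C(OC)OC)C(=O)C([Se]c2ccccc2)C[C@H]1C | intermediate (not isolated)
13 | selenoxide, (2S,3R)-2-(dimethoxymethyl)-3-methyl-5-(phenylseleninyl)-2-(prop-2-en-1-yl)cyclopentan-1-one | C=CC[C@]1(C(OC)OC)C(=O)C([Se](=O)c2ccccc2)C[C@H]1C | intermediate (not isolated)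
14 | (4R,5S)-5-(dimethoxymethyl)-4-methyl-5-(prop-2-en-1-yl)cyclopent-2-en-1-one | C=CC[C@]1(C(OC)OC)C(=O)C=C[C@H]1C | intermediate
15 | 4-bromoveratrole, 4-bromo-1,2-dimethoxybenzene | COc1ccc(Br)cc1OC | starting material
16 | (3,4-dimethoxyphenyl)magnesium bromide | COc1ccc([Mg]Br)cc1OC | intermediate (not isolated)
17 | bromomagnesium enolate of 18 (C8–O–MgBr, C1=C8; ring configuration as in 18) | C=CC[C@]1(C(OC)OC)C(O[Mg]Br)=C[C@H](c2ccc(OC)c(OC)c2)[C@H]1C | intermediate (not isolated)
18 | (2S,3R,4S)-4-(3,4-dimethoxyphenyl)-2-(dimethoxymethyl)-3-methyl-2-(prop-2-en-1-yl)cyclopentan-1-one | C=CC[C@]1(C(OC)OC)C(=O)C[C@H](c2ccc(OC)c(OC)c2)[C@H]1C | intermediate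
19 | methoxyacetyl chloride, 2-methoxyacetyl chloride | COCC(=O)Cl | starting material
20 | (2S,3R,4R,5S)-3-(3,4-dimethoxyphenyl)-5-(dimethoxymethyl)-2-(2-methoxyacetyl)-4-methyl-5-(prop-2-en-1-yl)cyclopentan-1-one (diketo form drawn) | C=CC[C@]1(C(OC)OC)C(=O)[C@@H](C(=O)COC)[C@H](c2ccc(OC)c(OC)c2)[C@H]1C | intermediate
21 | (1S,2R,3R,4S)-3-(3,4-dimethoxyphenyl)-4-(2-methoxyacetyl)-2-methyl-5-oxo-1-(prop-2-en-1-yl)cyclopentane-1-carbaldehyde | C=CC[C@]1(C=O)C(=O)[C@@H](C(=O)COC)[C@H](c2ccc(OC)c(OC)c2)[C@H]1C | intermediate (not isolated)
22 | (1S,5S,6R,7R)-7-(3,4-dimethoxyphenyl)-4-hydroxy-3-methoxy-6-methyl-5-(prop-2-en-1-yl)bicyclo[3.2.1]octane-2,8-dione (C3 and C4 unspecified) | C=CC[C@]12C(O)C(OC)C(=O)[C@H](C1=O)[C@H](c1ccc(OC)c(OC)c1)[C@H]2C | intermediate (not isolated)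
23 | kadsurenin D, (1S,5S,6R,7R)-7-(3,4-dimethoxyphenyl)-3-methoxy-6-methyl-5-(prop-2-en-1-yl)bicyclo[3.2.1]oct-3-ene-2,8-dione | C=CC[C@]12C=C(OC)C(=O)[C@H](C1=O)[C@H](c1ccc(OC)c(OC)c1)[C@H]2C | target

## Step count and least certain steps

Total step count: 11. Longest linear sequence: 11 steps (1 to 23); 7, 15 and 19 enter as purchased materials.

**Step 2 (key step).** The most likely failure is loss of HBr by elimination or direct substitution by methoxide outrunning the 3-exo-tet closure, since the tertiary side-chain bromide is labile. Prolonged base could also move the double bond of 4 into conjugation with the ester, and ozonolysis would then cut the ring. Fallback: a Wolff ring contraction that forms the same C5–C8 bond without halogen. It sets out from 1 and returns at 4. The kinetic α′-enolate of 1 (LiN(SiMe3)2, THF, −78 °C) is trifluoroacetylated with 2,2,2-trifluoroethyl trifluoroacetate to give (3R)-3-methyl-6-(propan-2-ylidene)-2-(2,2,2-trifluoroacetyl)cyclohexan-1-one F1. Diazo transfer with methanesulfonyl azide and Et3N, with loss of the trifluoroacetyl group, gives (3R)-2-diazo-3-methyl-6-(propan-2-ylidene)cyclohexan-1-one F2. Irradiation in MeOH expels nitrogen, the alkenyl carbon migrates, and the ketene is trapped as 4.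

**Step 11.** Enolisation toward C3 may be too slow, leaving the diketone in its unproductive C1 enol; hot acid could then hydrolyse the enol ether of the product or let the oxocarbenium ion at C4 react with the allyl alkene. Fallback: ring closure by an intramolecular Horner–Wadsworth–Emmons reaction, in which C3 is activated by phosphorus and the olefination is irreversible. It sets out from 20 and returns at 23. The dianion of 20 (LiN(iPr)2, 2.2 equiv, THF) reacts at its terminal, more basic carbon C3 with ClP(OEt)2, and oxidation with H2O2 gives diethyl {2-[(1S,2R,3R,4S)-2-(3,4-dimethoxyphenyl)-4-(dimethoxymethyl)-3-methyl-5-oxo-4-(prop-2-en-1-yl)cyclopentyl]-1-methoxy-2-oxoethyl}phosphonate F3. Mild aqueous acid frees diethyl {2-[(1S,2R,3R,4S)-2-(3,4-dimethoxyphenyl)-4-formyl-3-methyl-5-oxo-4-(prop-2-en-1-yl)cyclopentyl]-1-methoxy-2-oxoethyl}phosphonate F4. LiCl and DBU in MeCN then close the C3=C4 bond to give 23.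

**Step 10.** O-acylation of the ambident enolate and proton exchange between product and unreacted enolate can lower conversion, the more so as C1 lies next to the aryl-bearing carbon. Fallback: an aldol–oxidation sequence, which cannot give an enol ester. It sets out from 18 and returns at 20. The lithium enolate of 18 adds to methoxyacetaldehyde at −78 °C to give (2S,3R,4R,5R)-4-(3,4-dimethoxyphenyl)-2-(dimethoxymethyl)-5-(1-hydroxy-2-methoxyethyl)-3-methyl-2-(prop-2-en-1-yl)cyclopentan-1-one F5, and Dess–Martin periodinane oxidises the β-hydroxy ketone to 20.

**Step 9.** Conjugate addition to the enone, whose C5 is fully substituted, may be slow enough for 1,2-addition to compete, and the allyl group on the face that the aryl group must take may erode facial selectivity. Fallback: rhodium-catalysed conjugate addition of (3,4-dimethoxyphenyl)boronic acid ([Rh(cod)Cl]2, KOH, dioxane/H2O, 50 °C). It does not add to the carbonyl, and a chiral diphosphine matched to the substrate bias can be added to reinforce the selectivity. It sets out from 14 and returns at 18 with no new intermediate.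

**Step 4.** Facial discrimination by a single adjacent methyl group may be incomplete, and part of the enolate may react at oxygen. Fallback: deliver the allyl group intramolecularly. It sets out from 6 and returns at 8. O-allylation of the enol of 6 (allyl alcohol, PPh3, diisopropyl azodicarboxylate) gives methyl (5R)-5-methyl-2-(prop-2-en-1-yloxy)cyclopent-1-ene-1-carboxylate F6. Heating in toluene brings about the Claisen rearrangement, which transfers the allyl group to C5 across the face opposite the neighbouring methyl group.

## Further compounds

F1 | step 2 | (3R)-3-methyl-6-(propan-2-ylidene)-2-(2,2,2-trifluoroacetyl)cyclohexan-1-one | C[C@@H]1CCC(=C(C)C)C(=O)C1C(=O)C(F)(F)F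
F2 | step 2 | (3R)-2-diazo-3-methyl-6-(propan-2-ylidene)cyclohexan-1-one | C[C@@H]1CCC(=C(C)C)C(=O)C1=[N+]=[N-]
F3 | step 11 | diethyl {2-[(1S,2R,3R,4S)-2-(3,4-dimethoxyphenyl)-4-(dimethoxymethyl)-3-methyl-5-oxo-4-(prop-2-en-1-yl)cyclopentyl]-1-methoxy-2-oxoethyl}phosphonate | C=CC[C@]1(C(OC)OC)C(=O)[C@@H](C(=O)C(OC)P(=O)(OCC)OCC)[C@H](c2ccc(OC)c(OC)c2)[C@H]1C
F4 | step 11 | diethyl {2-[(1S,2R,3R,4S)-2-(3,4-dimethoxyphenyl)-4-formyl-3-methyl-5-oxo-4-(prop-2-en-1-yl)cyclopentyl]-1-methoxy-2-oxoethyl}phosphonate | C=CC[C@]1(C=O)C(=O)[C@@H](C(=O)C(OC)P(=O)(OCC)OCC)[C@H](c2ccc(OC)c(OC)c2)[C@H]1C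
F5 | step 10 | (2S,3R,4R,5R)-4-(3,4-dimethoxyphenyl)-2-(dimethoxymethyl)-5-(1-hydroxy-2-methoxyethyl)-3-methyl-2-(prop-2-en-1-yl)cyclopentan-1-one | C=CC[C@]1(C(OC)OC)C(=O)[C@@H](C(O)COC)[C@H](c2ccc(OC)c(OC)c2)[C@H]1C
F0 | step 9 | none | none
F6 | step 4 | methyl (5R)-5-methyl-2-(prop-2-en-1-yloxy)cyclopent-1-ene-1-carboxylate | C=CCOC1=C(C(=O)OC)[C@H](C)CC1
A1 | alternative 1 | {[(3R,4R)-3-(3,4-dimethoxyphenyl)-4-methyl-5-(prop-2-en-1-yl)cyclopent-1-en-1-yl]oxy}trimethylsilane | C=CCC1C(O[Si](C)(C)C)=C[C@H](c2ccc(OC)c(OC)c2)[C@H]1C
A2 | alternative 1 | methoxymalonyl dichloride, 2-methoxypropanedioyl dichloride | COC(C(=O)Cl)C(=O)Cl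
A3 | alternative 1 | (1S,5S,6R,7R)-7-(3,4-dimethoxyphenyl)-4-hydroxy-3-methoxy-6-methyl-5-(prop-2-en-1-yl)bicyclo[3.2.1]oct-3-ene-2,8-dione | C=CC[C@]12C(O)=C(OC)C(=O)[C@H](C1=O)[C@H](c1ccc(OC)c(OC)c1)[C@H]2C
A4 | alternative 2 | dimethyl 2-[(3,4-dimethoxyphenyl)methylidene]-4-ethylidene-3-oxohexanedioate | COC(=O)CC(=CC)C(=O)C(=Cc1ccc(OC)c(OC)c1)C(=O)OC
A5 | alternative 2 | copper bis(trifluoromethanesulfonate), Cu(OTf)2 | [Cu+2].[O-]S(=O)(=O)C(F)(F)F.[O-]S(=O)(=O)C(F)(F)F
A6 | alternative 2 | allyltrimethylsilane, trimethyl(prop-2-en-1-yl)silane | C=CC[Si](C)(C)C
A7 | alternative 2 | methyl (1S,3R,4R,5R)-5-(3,4-dimethoxyphenyl)-3-(2-methoxy-2-oxoethyl)-4-methyl-2-oxo-3-(prop-2-en-1-yl)cyclopentane-1-carboxylate | C=CC[C@]1(CC(=O)OC)C(=O)[C@@H](C(=O)OC)[C@H](c2ccc(OC)c(OC)c2)[C@H]1C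
A8 | alternative 3 | 3-[2,5-dioxo-1-(prop-2-en-1-yl)cyclopentyl]propanal | C=CCC1(CCC=O)C(=O)CCC1=O
A9 | alternative 3 | (1R,2S,5S)-2-hydroxy-5-(prop-2-en-1-yl)bicyclo[3.2.1]octane-6,8-dione | C=CC[C@]12CC[C@H](O)[C@H](C1=O)CC2=O
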